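Readings and results come from a simulation on assumed constants, and the scatter is random.

A small charge of solid substrate, the south-west run, shows you where the solid goes before you reckon the larger flask.

- south-west: solid substrate 0.55 M; gas phase 200 mM (held); run made earlier
- flask: solid substrate 1.1 M; gas phase 200 mM (held); time 8.0 min

south-west run (percent of the solid substrate charged)

| time / min | target / % | solid substrate / % |
|---|---|---|
| 0.417 | 1.2 | 83.8 |
| 0.833 | 0.9 | 69.8 |
| 1.33 | 4.7 | 49.5 |
| 1.50 | 7.6 | 43.7 |
| 2.00 | 10.3 | 26.2 |
| 2.50 | 10.7 | 8.4 |

(each reading ± 1 percentage point)

* target at 8.0 min, in percent of the solid substrate charged
* the change that raises the amount of target at 8.0 min, in percent of the solid substrate charged most ("none" if none brings more than 2 percentage points) (zeta / alpha / epsilon / beta / none)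
* amount of target at 8.0 min, in percent of the solid substrate charged, after zeta

- zeta: doubling the transfer coefficient of the gas phase, all else as stated
- alpha: doubling the solubility of the solid substrate, all else as stated
- epsilon: doubling the saturation concentration of gas phase, all else as stated
- beta: doubling the dissolution coefficient of the solid substrate, all else as stated

1. Start with the first rung. Between the first and last readings of the south-west run, the solid substrate falls at about 0.199 M min⁻¹, so at that rate the south-west charge lasts 2.76 min.

2. Now look at what this loss yields. At 2.50 min the south-west run shows 8.4% of its solid substrate left but only 10.7% of target. In that run the loss of solid is therefore the large quantity, and target is a small correction to it. That reading gives 11.7%, the target share, meaning target formed per amount of solid substrate lost, a kind of selectivity. Its target reading carries a scatter of 1 percentage point.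

3. The next rung is the flask. At the same rate, its charge lasts 5.53 min, which is longer than the south-west charge.

4. The last rung is the asked time, 8.0 min, which is longer still. So your reckoning has the whole charge out of the solid by then. If the share carries over, your reckoning gives 11.7% of target in the flask.

5. The forecast differs from this reckoning, with 22% of target, epsilon as the best change and 41% after zeta: “That points to gas transfer as the limit, not substrate supply.”

6. The flask gives 9.01% of target, with solid substrate at 0%. The best change is epsilon, the doubling of the saturation concentration of gas phase, worth 9.6 points, and zeta, the doubling of the transfer coefficient of the gas phase, gives 14.2%.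

    gas phase ⇌ dissolved gas, rate k1*(csat - [dissolved gas]) (kL = 0.00431 s⁻¹)
    starting material + dissolved gas ⇌ target (K = 17.4 M⁻¹, k = 0.275 M⁻¹ s⁻¹)
    starting material → side product (k = 0.0201 s⁻¹)
    solid substrate ⇌ starting material, rate k4*(cs4 - [starting material]) while solid is left; crystals form when [starting material] > cs4 (solubility = 1.10 M, k = 0.00337 s⁻¹)

Your reckoned 11.7% of target stands against 9.01% in this flask, where side product reaches 88.7%. Now carry the same reckoning to the neighbouring flask charged with 2.8 M, read at the same time. At the rate read from the south-west run, your reckoning takes 56.9% of that charge out of the solid, and the share turns this into 6.66% of target. The neighbouring flask shows 43.8% of its solid substrate left, so 56.2% has left the solid, and it holds 7.33% of target.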